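**Retrosynthetic overview** (terpenoid numbering: C1 and C5 are the ring-fusion carbons, C4 is the quaternary carbon, C10 bears C14, C7 bears C11)
1. Target ⇒ three O-demethylations, then Br→isovaleryl and Br→CHO by bromine–lithium exchange ⇒ 4-(3,5-dibromo-2,4,6-trimethoxybenzyl)guai-5-en-11-ol ⇒ removal of C3=O and reductive cleavage of C2–C10 ⇒ a 2,10-cycloguai-5-en-3-one.
2. Key disconnection: this tricycle ⇒ an isomeric decalin, a 10-epi-eudesma-1,5-dien-3-one, by a photochemical 1,2-vinyl shift. The cyclopentane C1–C5 arises by contraction of the six-membered ring A (C1–C5 plus C10), while ring B (C5–C10) takes up C1 and becomes the cycloheptene.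
3. Enabling feature: the enone bond C1=C2 and the bond C5=C6 both hang on quaternary C10 (a di-π-methane array inside ring A). C4 and C10 carry no hydrogen. The angular methyl at C10 first steers the benzylation at C4 and then relays its configuration to C1.
4. Decalin ⇒ deconjugative C4-benzylation of the cross-conjugated dienone ⇒ dehydrogenation, alkene hydration, and Robinson annulation of (+)-dihydrocarvone with ethyl vinyl ketone.
5. Order of ring formation: ring B (chiral pool) → six-membered ring A (annulation) → five-membered ring, seven-membered ring and a temporary cyclopropane together (key step) → cyclopropane opened again.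

Key step: step 7

Remark: α/β refer to the usual drawing with the C7 side chain β. The target then has 1β-H, 10β-H (10α-methyl), 4α-methyl and 4β-CH2Ar.
Remark: commercial (+)-dihydrocarvone is a mixture of C2 epimers. This does not matter, because C2 is erased by enolisation in step 1.

Step 1
Reactants: 1 (+)-dihydrocarvone; 2 ethyl vinyl ketone
Product: 4 (−)-10-epi-α-cyperone, via Michael adduct 3 (not isolated)
Conditions: KOH (0.2 equiv), EtOH, −10 °C to rt; then reflux
Reagents that add atoms: none
Why: Robinson annulation (Michael addition, aldol condensation), in which the thermodynamic enolate of 1 should add to 2 by the stereoelectronically preferred axial attack that leads mainly to the 10-epi series, so that C10 (10α-methyl) is set by C7.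

Step 2
Reactants: 4 (−)-10-epi-α-cyperone
Product: 5 10-epi-carissone
Conditions: Co(acac)2 (10 mol %), PhSiH3, O2 (1 atm), THF, rt
Reagents that add atoms: dioxygen O=O
Why: Mukaiyama hydration (hydrogen-atom transfer from a cobalt hydride, then O2 capture) is Markovnikov-selective for the electron-rich 1,1-disubstituted alkene, should leave the tetrasubstituted enone bond alone, and creates no stereocentre.

Step 3
Reactants: 5 10-epi-carissone
Product: 6 11-hydroxy-10-epi-eudesma-1,4-dien-3-one
Conditions: DDQ, 1,4-dioxane, reflux
Reagents that add atoms: none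
Why: DDQ dehydrogenation of a 4-en-3-one under neutral conditions runs through enolisation at C2 and hydride loss from C1 and should give the cross-conjugated 1,4-dien-3-one without touching C7, C10 or the carbinol.

Step 4
Reactants: 7 2,4,6-trimethoxytoluene
Product: 8 3,5-dibromo-2,4,6-trimethoxytoluene
Conditions: NBS (2.1 equiv), MeCN, 0 °C to rt
Reagents that add atoms: N-bromosuccinimide O=C1CCC(=O)N1Br
Why: Electrophilic aromatic bromination fills the two equivalent, highly nucleophilic free positions, so the later benzylic halide cannot alkylate itself and already carries the handles for both carbonyl groups.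

Step 5
Reactants: 8 3,5-dibromo-2,4,6-trimethoxytoluene
Product: 9 3,5-dibromo-2,4,6-trimethoxybenzyl bromide
Conditions: NBS (1.05 equiv), AIBN (5 mol %), PhCF3, reflux
Reagents that add atoms: N-bromosuccinimide O=C1CCC(=O)N1Br
Why: Wohl–Ziegler bromination should be clean because, with the ring fully substituted, the aryl methyl group holds the only benzylic C–H bonds.

Step 6
Reactants: 6 11-hydroxy-10-epi-eudesma-1,4-dien-3-one; 9 3,5-dibromo-2,4,6-trimethoxybenzyl bromide
Product: 10 4β-(3,5-dibromo-2,4,6-trimethoxybenzyl)-11-hydroxy-10-epi-eudesma-1,5-dien-3-one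
Conditions: KOtBu (1.1 equiv), t-BuOH/THF, 0 °C; then 9, 0 °C to rt
Reagents that add atoms: none
Why: Deconjugative α-alkylation of an extended enolate (as in the 4,4-dialkylation of steroidal 4-en-3-ones and 1,4-dien-3-ones), in which 6 is acidic only at C6, the trienolate reacts at C4 and moves the double bond to C5=C6, and the benzyl group should enter from the β face, anti to the axial 10α-methyl group, which sets C4.

Step 7
Reactants: 10 4β-(3,5-dibromo-2,4,6-trimethoxybenzyl)-11-hydroxy-10-epi-eudesma-1,5-dien-3-one
Product: 11 4β-(3,5-dibromo-2,4,6-trimethoxybenzyl)-11-hydroxy-2,10-cycloguai-5-en-3-one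
Conditions: hν (350–366 nm, Pyrex), degassed benzene (5 mM), 20 °C
Reagents that add atoms: none
Why: Proposed new method: n→π* excitation and intersystem crossing give the twisted enone triplet, whose β-carbon C1 bonds to C5 of the C5=C6 bond held next to it by C10; the resulting cyclopropyldicarbinyl diradical breaks its C5–C10 bond (C5=C6 returns, radicals stay at C2 next to the carbonyl and at tertiary C10), and after spin inversion C2 and C10 join. The closest known reaction types are the lumiketone (type A) rearrangement of 4,4-dialkylcyclohex-2-enones and the di-π-methane 1,2-vinyl shift of 4-alkyl-4-vinylcyclohex-2-enones; new is that the migrating vinyl carbon C5 is itself a member of the enone ring. Ring closure modes: the cyclopentanone C1–C5 arises by contraction of six-membered ring A (C1–C5 plus C10) through 3-exo bridging and reopening, the same bond exchange inserts C1 into ring B and expands it to the cycloheptene, and the cyclopropane C1–C2–C10 closes by 3-exo recombination of the 1,3-diradical. Stereocontrol: C5 can reach C1 only on the face of ring A opposite to the angular methyl group, because ring B must stay cis-fused to the transient C1–C5–C10 cyclopropane, so the configuration of C10 is relayed to C1 (1β-H); C2 (2β-H) and C10 (methyl exo, C9 endo) follow from the only possible cis fusion of the new cyclopropane to both rings, and C4 and C7 are untouched. Selectivity: C1–C5 bridging must beat α-cleavage with 1,3-acyl shift and the oxa-di-π-methane path of the C3=O/C5=C6 pair, and closure must beat the 1,2-shift of H1 to C10. The substrate helps because the lowest triplet and its spin density lie on C1=C2 rather than on the carbonyl carbon, C4 and C10 bear no hydrogen, the fully substituted bromoarene does not absorb above 330 nm and is hard to oxidise, and the non-polar solvent disfavours the zwitterionic hydrogen shift.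

Step 8
Reactants: 11 4β-(3,5-dibromo-2,4,6-trimethoxybenzyl)-11-hydroxy-2,10-cycloguai-5-en-3-one
Product: 12 4β-(3,5-dibromo-2,4,6-trimethoxybenzyl)-11-hydroxyguai-5-en-3-one
Conditions: SmI2 (2.5 equiv), H2O (excess), THF, 0 °C
Reagents that add atoms: none
Why: Ketyl fragmentation of a cyclopropyl ketone, in which the C3 ketyl should cleave the outer bond C2–C10 (the one that overlaps with the ketyl orbital in a bicyclo[3.1.0]hexan-2-one) to give the tertiary C10 radical, and hydrogen delivery from samarium-bound water, held on the β face by the C11 carbinol, anti to C2 and syn to H1, should set 10β-H, while aryl bromides are expected to survive SmI2–H2O without HMPA.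

Step 9
Reactants: 12 4β-(3,5-dibromo-2,4,6-trimethoxybenzyl)-11-hydroxyguai-5-en-3-one
Product: 14 4β-(3,5-dibromo-2,4,6-trimethoxybenzyl)guai-5-en-11-ol, via hydrazone 13 (not isolated)
Conditions: N2H4·H2O, KOH, diethylene glycol, 130 °C, then 200 °C
Reagents that add atoms: none
Why: Wolff–Kishner reduction (Huang-Minlon procedure) removes the activating C3 carbonyl under purely basic conditions that carbinol, aryl ethers and aryl bromides should tolerate, and quaternary C4 keeps the C5=C6 bond from migrating, so no stereocentre is touched.

Step 10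
Reactants: 15 isovaleryl chloride
Product: 16 N-methoxy-N,3-dimethylbutanamide
Conditions: MeNHOMe·HCl, Et3N (2.2 equiv), CH2Cl2, 0 °C to rt
Reagents that add atoms: N,O-dimethylhydroxylamine hydrochloride CNOC.Cl
Why: N-acylation of the hydroxylamine by the acid chloride (Weinreb amide synthesis) is a standard reaction.

Step 11
Reactants: 14 4β-(3,5-dibromo-2,4,6-trimethoxybenzyl)guai-5-en-11-ol; 16 N-methoxy-N,3-dimethylbutanamide
Product: 18 tri-O-methyl ether of the target, via lithium hemiaminal 17 (not isolated)
Conditions: n-BuLi (2.1 equiv), THF, −78 °C; 16, −78 to −40 °C; n-BuLi (1.1 equiv), −78 °C; DMF; 1 M HCl work-up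
Reagents that add atoms: N,N-dimethylformamide CN(C)C=O
Why: Bromine–lithium exchange followed by Weinreb ketone synthesis, whose chelated tetrahedral adduct 17 should persist at low temperature through the second exchange and the formylation with DMF; the two bromines are equivalent, so no regiochemical question arises, and the first equivalent of n-BuLi only deprotonates the carbinol.

Step 12
Reactants: 18 tri-O-methyl ether of the target
Product: 19 CNP0583424.1
Conditions: EtSNa (10 equiv), DMF, 110 °C; then 1 M HCl
Reagents that add atoms: none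
Why: SN2 O-demethylation of aryl methyl ethers by thiolate, in which every methoxy group is ortho to a carbonyl group and therefore gives a stabilised phenoxide, and the acid-free medium should spare the tertiary carbinol, the C5=C6 bond and all four stereocentres.

**Compound list**
1 | (+)-dihydrocarvone, (2R,5R)-2-methyl-5-(prop-1-en-2-yl)cyclohexan-1-one | C[C@@H]1CC[C@H](CC1=O)C(C)=C | starting material
2 | ethyl vinyl ketone (pent-1-en-3-one) | CCC(=O)C=C | starting material
3 | Michael adduct, (2R,5R)-2-methyl-2-(3-oxopentyl)-5-(prop-1-en-2-yl)cyclohexan-1-one | CCC(=O)CC[C@@]1(C)CC[C@H](CC1=O)C(C)=C | intermediate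
4 | (−)-10-epi-α-cyperone, (4aR,7R)-1,4a-dimethyl-7-(prop-1-en-2-yl)-4,4a,5,6,7,8-hexahydronaphthalen-2(3H)-one | CC1=C2C[C@H](C(C)=C)CC[C@]2(C)CCC1=O | intermediate
5 | 10-epi-carissone, 11-hydroxy-10-epi-eudesm-4-en-3-one (10α-methyl, 7β side chain) | CC1=C2C[C@H](C(C)(C)O)CC[C@]2(C)CCC1=O | intermediate
6 | 11-hydroxy-10-epi-eudesma-1,4-dien-3-one (10α-methyl, 7β side chain) | CC1=C2C[C@H](C(C)(C)O)CC[C@]2(C)C=CC1=O | intermediate
7 | 2,4,6-trimethoxytoluene | Cc1c(OC)cc(OC)cc1OC | starting material
8 | 3,5-dibromo-2,4,6-trimethoxytoluene | Cc1c(OC)c(Br)c(OC)c(Br)c1OC | intermediate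
9 | 3,5-dibromo-2,4,6-trimethoxybenzyl bromide | BrCc1c(OC)c(Br)c(OC)c(Br)c1OC | intermediate
10 | 4β-(3,5-dibromo-2,4,6-trimethoxybenzyl)-11-hydroxy-10-epi-eudesma-1,5-dien-3-one (4α-methyl, 10α-methyl, 7β side chain) | O=C1C=C[C@@]2(C)CC[C@@H](C(C)(C)O)C=C2[C@@]1(C)Cc3c(OC)c(Br)c(OC)c(Br)c3OC | intermediate
11 | 4β-(3,5-dibromo-2,4,6-trimethoxybenzyl)-11-hydroxy-2,10-cycloguai-5-en-3-one (cyclopropane C1–C2–C10 on the α face, 1β-H, 2β-H, C14 methyl exo, 4α-methyl, 7β side chain) | O=C1[C@H]2[C@H]3C(=C[C@H](C(C)(C)O)CC[C@@]23C)[C@@]1(C)Cc4c(OC)c(Br)c(OC)c(Br)c4OC | intermediate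
12 | 4β-(3,5-dibromo-2,4,6-trimethoxybenzyl)-11-hydroxyguai-5-en-3-one (1β-H, 10β-H, 10α-methyl, 4α-methyl, 7β side chain) | O=C1C[C@H]2C(=C[C@H](C(C)(C)O)CC[C@H]2C)[C@@]1(C)Cc3c(OC)c(Br)c(OC)c(Br)c3OC | intermediate
13 | hydrazone of 12 | NN=C1C[C@H]2C(=C[C@H](C(C)(C)O)CC[C@H]2C)[C@@]1(C)Cc3c(OC)c(Br)c(OC)c(Br)c3OC | intermediate
14 | 4β-(3,5-dibromo-2,4,6-trimethoxybenzyl)guai-5-en-11-ol (configuration as in 12) | COc1c(Br)c(OC)c(Br)c(OC)c1C[C@@]2(C)CC[C@H]3C2=C[C@H](C(C)(C)O)CC[C@H]3C | intermediate
15 | isovaleryl chloride (3-methylbutanoyl chloride) | CC(C)CC(=O)Cl | starting material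
16 | N-methoxy-N,3-dimethylbutanamide | CC(C)CC(=O)N(C)OC | intermediate
17 | dilithium salt of the tetrahedral adduct of the monolithiated arene to 16 (C11 alkoxide, remaining aryl bromide; hemiaminal carbon not defined) | [Li+].[Li+].CC(C)CC([O-])(N(C)OC)c1c(OC)c(Br)c(OC)c(C[C@@]2(C)CC[C@H]3C2=C[C@H](C(C)(C)[O-])CC[C@H]3C)c1OC | intermediate
18 | tri-O-methyl ether of the target, 3-formyl-5-isovaleryl-2,4,6-trimethoxybenzyl group at C4β of guai-5-en-11-ol | CC(C)CC(=O)c1c(OC)c(C=O)c(OC)c(C[C@@]2(C)CC[C@H]3C2=C[C@H](C(C)(C)O)CC[C@H]3C)c1OC | intermediate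
19 | CNP0583424.1 | CC(C)CC(=O)c1c(O)c(C=O)c(O)c(C[C@@]2(C)CC[C@H]3C2=C[C@H](C(C)(C)O)CC[C@H]3C)c1O | target

**Step count:** 12 steps in total. The longest linear sequence has 9 steps (1, 2, 3, 6, 7, 8, 9, 11, 12).

**Steps most likely to fail**

Step 7.
- Process at risk: the excited state may be drained by α-cleavage at C3–C4 with 1,3-acyl shift, or by oxa-di-π-methane bridging. Both paths need the C5=C6 bond. The 1,3-diradical may also end in the 1,2-hydrogen shift instead of closing.

Step 8.
- Process at risk: loss of aryl bromine, further reduction of the liberated ketone by divalent samarium, or low facial selectivity in the hydrogen delivery at C10.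
- Fallback: it sets out from 11 and comes back at 14, so step 9 is bypassed. The ketyl is replaced by a carbon radical, and the deoxygenation is merged with the ring opening.
- NaBH4 (MeOH, 0 °C) would give the cyclopropyl carbinol F1. Its C3 configuration is of no consequence.
- 1,1'-Thiocarbonyldiimidazole with DMAP should acylate only the secondary hydroxyl group and give the thiocarbonylimidazolide F2.
- Barton–McCombie conditions (Bu3SnH, AIBN, toluene, 90 °C) would generate the C3 cyclopropylcarbinyl radical. This radical opens the outer bond C2–C10 and picks up hydrogen at C10, giving the guaia-2,5-diene F3.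
- Diimide (TsNHNH2, NaOAc, aqueous DME, reflux) should then saturate only the cis-disubstituted C2=C3 bond and give 14.

Step 11.
- Process at risk: collapse of the tetrahedral adduct before or during the second exchange, which would let the aryllithium attack the free ketone.
- Fallback: it sets out from 14 and comes back at 18. The ketone is carried through the second lithiation one oxidation level lower.
- Exchange with n-BuLi (2.1 equiv, THF, −78 °C) and addition to isovaleraldehyde would give an inert lithium alkoxide. A second exchange followed by DMF would give the hydroxy aldehyde F4 as a mixture of carbinol epimers.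
- Dess–Martin periodinane (CH2Cl2, rt) would oxidise only the secondary benzylic carbinol and give 18.

**Further compounds**
F1 | step 8 | C3 carbinol of 11 (C3 not defined) | OC1[C@H]2[C@H]3C(=C[C@H](C(C)(C)O)CC[C@@]23C)[C@@]1(C)Cc4c(OC)c(Br)c(OC)c(Br)c4OC
F2 | step 8 | O-(imidazol-1-ylthiocarbonyl) derivative of F1 | S=C(OC1[C@H]2[C@H]3C(=C[C@H](C(C)(C)O)CC[C@@]23C)[C@@]1(C)Cc4c(OC)c(Br)c(OC)c(Br)c4OC)n5ccnc5
F3 | step 8 | 4β-(3,5-dibromo-2,4,6-trimethoxybenzyl)guaia-2,5-dien-11-ol | C1=C[C@H]2C(=C[C@H](C(C)(C)O)CC[C@H]2C)[C@@]1(C)Cc3c(OC)c(Br)c(OC)c(Br)c3OC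
F4 | step 11 | hydroxy aldehyde, 18 with CH(OH) in place of the ketone C=O (carbinol carbon not defined) | CC(C)CC(O)c1c(OC)c(C=O)c(OC)c(C[C@@]2(C)CC[C@H]3C2=C[C@H](C(C)(C)O)CC[C@H]3C)c1OC
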